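* the exponent of [starting material] in the starting rate at the charge of the noon run (at the point where two percent of the starting material have become target) (one fixed amount of target, the same in the runs compared)
* target in the dawn run at 90 min, as a share of the starting material charged

**The clock.** I began with the clock. The noon and autumn runs were the readings I had, and the dawn run repeats the noon charge but is read at 90 min, later than the last noon reading.

| setting | noon | autumn | dawn |
|---|---|---|---|
| starting material | 0.600 M | 1.20 M | 0.600 M |
| time |  |  | 90 min |

| run | time / min | [target] / M |
|---|---|---|
| noon run | 1.3 | 0.0448 |
| noon run | 4.0 | 0.1259 |
| noon run | 7.7 | 0.2212 |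
| noon run | 12 | 0.3057 |
| noon run | 18 | 0.3908 |
| noon run | 23 | 0.4377 |
| noon run | 30 | 0.4709 |
| autumn run | 1.3 | 0.0727 |
| autumn run | 4.0 | 0.2135 |
| autumn run | 7.7 | 0.3800 |
| autumn run | 12 | 0.5407 |
| autumn run | 18 | 0.7136 |
| autumn run | 23 | 0.8129 |
| autumn run | 30 | 0.9039 |

(scatter of a reading: 0.002 M)

- Overall: starting material -> target.
- Constant volume, constant temperature.
- What is held in complexes is read along with the free species.
- An order is taken over about fifteen percent of the charge, up and down.

**Main step.** I first took the one step starting material → target, as first order, and defined the charge lifetime τ as the noon charge divided by the noon rate over the first reading: 17.4 min. The dawn time then counts 5.17 lifetimes, so this step gave 99.4%.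

**A loss.** Next I compared equal remainders, found by subtracting target from the charge. The autumn run, between 12 min and 18 min, had a reckoned remainder of about 0.573 M and made target at 0.0288 M min⁻¹. The noon run, with a reckoned remainder of about 0.578 M, began at 0.0345 M min⁻¹. The autumn rate there was lower than the noon rate, and I read this deficit as a first-order loss of the roughly 0.600 M of extra autumn target, with constant 0.00941 min⁻¹. Placed after the main step, it brought my figure down to 50.6%.

**The rest.** Between the two charges the order, read over the first readings, averaged 0.698, and the autumn lifetime reckoned like τ was 21.5 min, longer than τ. At the dawn time, though, the first-order count with τ reckons hardly any of the charge as unturned, so I kept my figure.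

**The forecast.** The forecast gave an order of 0.75 and 85.5%, higher than my figure, holding that the dawn run had “essentially reached equilibrium”.

**The flask.** The dawn run gave 65.0% target at the time asked, and the order at the noon charge came to 0.77.

    2 starting material ⇌ substrate dimer, settled at all times (0.6370 L mol⁻¹)
    starting material → target (0.08100 min⁻¹)
    target → decomposed product (0.005742 min⁻¹)
    starting material → target (0.006960 min⁻¹)

The equations carry target → decomposed product, with constant 0.00574 min⁻¹. Counting target in the dawn run as formed about one lifetime τ after the start, I gave it about 72.6 min of exposure to that step, and the share of it surviving that long is 65.9%.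

(The data are simulated from invented constants; the scatter is artificial.)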